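**Retrosynthetic overview**

1. Guaiane numbering is used throughout: C1/C5 ring fusion, C4 carbinol, C6–C7–C8 triad, C10=C14 methylene; β is the face of H1 and of the C4 methyl group. The target is reached by triacetylation of the 3,4,6,8-tetraol, which comes from 1,3-syn reduction of a 6α-hydroxy-8-ketone.
2. Key disconnection: the seven-membered ring is cut at C6–C7 and C9–C10. One fragment is a trans-1,2-disubstituted cyclopentane carrying a C6 aldehyde on C5 and a C10≡C14 alkyne on C1. The other is a C7–C8–C9 ketone α,α′-dianion equivalent, a 2-siloxyallylboronate made from mesityl oxide. A one-pot (4+3) relay annulation joins them: allylboration, then gold-catalysed Conia-ene closure.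
3. Enabling feature: in the cycloheptane, C8 is a carbinol flanked by the C7 methine and the C9 methylene, C6 is oxygenated and C10 bears the exocyclic methylene. C7 and C9 are therefore the two α-carbons of a latent C8 ketone, and they can add to a C6 carbonyl and a C10≡C14 alkyne held 1,4 to each other (C6–C5–C1–C10) on the trans-substituted cyclopentane.
4. The cyclopentane comes from (S)-4-silyloxycyclopentenone. Its stereocentre directs the vinyl (C6) addition and, through that, the enolate oxidation (C4) and the alkynyl (C10/C14) addition; C3 is set by hydroxyl-directed reduction.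
5. Ring order: the five-membered ring is present from the start; the seven-membered ring is closed last, in step 11.

Key step: step 11

Step 1
Reactants: 1 (S)-4-(tert-butyldimethylsilyloxy)cyclopent-2-en-1-one
Product: 2 (S)-4-(tert-butyldimethylsilyloxy)-2-iodocyclopent-2-en-1-one
Conditions: iodine, pyridine, CH2Cl2, 0 °C to 23 °C
Reagents that add atoms: iodine, [I][I]
Why: Pyridine-mediated α-iodination of the enone (conjugate addition of pyridine, iodination of the enolate, elimination) should give the 2-iodoenone without touching the silyloxy stereocentre.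

Step 2
Reactants: 2 (S)-4-(tert-butyldimethylsilyloxy)-2-iodocyclopent-2-en-1-one
Product: 3 (S)-4-(tert-butyldimethylsilyloxy)-2-methylcyclopent-2-en-1-one
Conditions: SnMe4, Pd2(dba)3 (2.5 mol %), AsPh3, CuI, NMP, 50 °C
Reagents that add atoms: tetramethylstannane, C[Sn](C)(C)C
Why: Base-free, copper-assisted Stille coupling of the α-iodoenone should install the C15 methyl group without β-elimination of the silyloxy group.

Step 3
Reactants: 3 (S)-4-(tert-butyldimethylsilyloxy)-2-methylcyclopent-2-en-1-one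
Product: 4 (3S,4S)-4-(tert-butyldimethylsilyloxy)-2-methyl-1-(trimethylsilyloxy)-3-vinylcyclopent-1-ene
Conditions: CH2=CHMgBr, CuBr·SMe2 (10 mol %), TMSCl, THF, −78 °C; Et3N quench
Reagents that add atoms: vinylmagnesium bromide, C=C[Mg]Br; chlorotrimethylsilane, C[Si](C)(C)Cl
Why: Copper-catalysed, TMSCl-accelerated conjugate addition should occur anti to the silyloxy group, which sets C5 with the C6 precursor on the β-face, and it traps the enolate regiospecifically as the C3=C4 enol silane.

Step 4
Reactants: 4 (3S,4S)-4-(tert-butyldimethylsilyloxy)-2-methyl-1-(trimethylsilyloxy)-3-vinylcyclopent-1-ene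
Product: 6 (4R,5S)-5-methyl-5-(trimethylsilyloxy)-4-vinylcyclopent-2-en-1-one, via α-trimethylsilyloxy ketone 5 (not isolated)
Conditions: m-CPBA (1.05 equiv), NaHCO3, CH2Cl2, −20 °C; then DBU, 0 °C to 23 °C
Reagents that add atoms: m-chloroperoxybenzoic acid, OOC(=O)c1cccc(Cl)c1
Why: Rubottom oxidation should epoxidise the enol silane on the α-face, anti to the adjacent vinyl group, which sets C4 (4α-O, 4β-methyl) after the 1,4-silyl shift; DBU then removes the β-silyloxy group by E1cB elimination to give the enone.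

Step 5
Reactants: 6 (4R,5S)-5-methyl-5-(trimethylsilyloxy)-4-vinylcyclopent-2-en-1-one
Product: 8 (2S,3R,4S)-4-ethynyl-2-hydroxy-2-methyl-3-vinylcyclopentan-1-one, via tris(trimethylsilyl) enol ether 7 (not isolated)
Conditions: TMSC≡CH, n-BuLi, THF, −78 °C; ZnBr2; then 6, TMSOTf, THF/Et2O, −40 °C; then K2CO3, MeOH, 23 °C
Reagents that add atoms: ethynyltrimethylsilane, C#C[Si](C)(C)C
Why: Silyl-triflate-promoted conjugate addition of the alkynylzinc reagent to the cyclopentenone should take place trans to the adjacent vinyl group, which sets C1 with the alkyne on the α-face, and methanolysis then removes all three trimethylsilyl groups.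

Step 6
Reactants: 8 (2S,3R,4S)-4-ethynyl-2-hydroxy-2-methyl-3-vinylcyclopentan-1-one
Product: 9 (1S,2S,4S,5R)-4-ethynyl-1-methyl-5-vinylcyclopentane-1,2-diol
Conditions: Me4NBH(OAc)3, AcOH/MeCN (1:1), −25 °C
Reagents that add atoms: none
Why: In this hydroxyl-directed reduction the acetoxyborohydride should exchange onto the 4α-hydroxyl group and deliver hydride intramolecularly to the α-face of the C3 ketone, giving the trans-diol (3β-OH).

Step 7
Reactants: 9 (1S,2S,4S,5R)-4-ethynyl-1-methyl-5-vinylcyclopentane-1,2-diol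
Product: 10 bis(triethylsilyl) ether of diol 9
Conditions: TESOTf (3 equiv), 2,6-lutidine, CH2Cl2, −78 °C to 0 °C
Reagents that add atoms: triethylsilyl trifluoromethanesulfonate, CC[Si](CC)(CC)OS(=O)(=O)C(F)(F)F
Why: The silyl triflate should silylate both the secondary and the hindered tertiary hydroxyl group, which later prevents retro-aldol cleavage of the β-oxy aldehyde and hydroalkoxylation of the alkyne.

Step 8
Reactants: 10 bis(triethylsilyl) ether of diol 9
Product: 12 (1R,2S,4S,5S)-2-ethynyl-5-methyl-4,5-bis(triethylsilyloxy)cyclopentane-1-carbaldehyde, via vicinal diol 11 (not isolated)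
Conditions: OsO4 (2 mol %), NaIO4 (4 equiv), 2,6-lutidine, 1,4-dioxane/H2O (3:1), 23 °C
Reagents that add atoms: sodium periodate, [Na+].[O-]I(=O)(=O)=O (terminal oxidant; its oxygen reaches the aldehyde through OsO4, O=[Os](=O)(=O)=O)
Why: Lemieux–Johnson oxidation should cleave the monosubstituted alkene chemoselectively, because OsO4 reacts far more slowly with the alkyne, and the lutidine buffer protects the α-stereocentre (C5) of the aldehyde.

Step 9
Reactants: 13 mesityl oxide (4-methylpent-3-en-2-one)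
Product: 15 tert-butyldimethyl[(4-methylpenta-1,3-dien-2-yl)oxy]silane, via lithium dienolate 14 (not isolated)
Conditions: LDA, THF, −78 °C; then TBSCl, DMPU, −78 °C to 23 °C
Reagents that add atoms: tert-butyldimethylsilyl chloride, CC(C)(C)[Si](C)(C)Cl
Why: Kinetic deprotonation at the α′-methyl group followed by O-silylation should give the cross-conjugated 2-siloxydiene.

Step 10
Reactants: 15 tert-butyldimethyl[(4-methylpenta-1,3-dien-2-yl)oxy]silane
Product: 16 tert-butyldimethyl{[(2E)-4-methyl-1-(4,4,5,5-tetramethyl-1,3,2-dioxaborolan-2-yl)pent-2-en-2-yl]oxy}silane (isopropyl cis to CH2B)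
Conditions: HBpin (1.1 equiv), Ni(cod)2 (2.5 mol %), PCy3 (2.5 mol %), toluene, 23 °C
Reagents that add atoms: pinacolborane, [H]B1OC(C)(C)C(C)(C)O1
Why: Proposed new method: zerovalent nickel with PCy3 should bind the s-cis conformer of the siloxydiene, transfer hydride from HBpin to the dimethyl-substituted terminus (C11) and form the C9–B bond by reductive elimination at the unhindered CH2 terminus of the resulting anti π-allyl, which places the isopropyl group cis to CH2B; the closest known reaction is the nickel-catalysed, (Z)-selective 1,4-hydroboration of alkyl-substituted 1,3-dienes with pinacolborane, which has not been shown for 2-siloxydienes.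

Step 11
Reactants: 12 (1R,2S,4S,5S)-2-ethynyl-5-methyl-4,5-bis(triethylsilyloxy)cyclopentane-1-carbaldehyde; 16 tert-butyldimethyl{[(2E)-4-methyl-1-(4,4,5,5-tetramethyl-1,3,2-dioxaborolan-2-yl)pent-2-en-2-yl]oxy}silane
Product: 18 6α-hydroxy-3β,4α-bis(triethylsilyloxy)-1βH,5αH,7αH-guai-10(14)-en-8-one, via borate ester 17 (not isolated)
Conditions: toluene (1 M), 4 Å MS, 40 °C; then [(2-biphenylyl)(t-Bu)2PAu(NCMe)]SbF6 (5 mol %), MeOH (3 equiv), CH2Cl2, 23 °C; aq. NaHCO3 work-up
Reagents that add atoms: none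
Why: Proposed new method: boronate 16 should act as a ketone α,α′-dianion equivalent in a relay (4+3) annulation: thermal allylboration of aldehyde 12 through a closed chair transition state forms C6–C7 and, by allylic transposition, unveils the C8(OTBS)=C9H2 enol silane only once this bond exists, and that enol silane then adds anti to the C10≡C14 alkyne activated by cationic monovalent gold, with protodeauration by MeOH, to form C9–C10 and the exocyclic methylene. The closest known reactions are the allylboration of α-branched aldehydes with (Z)-γ-substituted allylboronates and the gold-catalysed Conia-ene cyclisation of silyl enol ethers onto terminal alkynes, which is known for 7-exo-dig closures; their coupling through a 2-siloxyallylboron reagent in one flask is new. The seven-membered ring closes in the 7-exo-dig mode on the pre-set trans-1,2-disubstituted cyclopentane, so the trans ring fusion is carried in and not created. C7 is controlled by the reagent geometry (the isopropyl group cis to CH2B sits axial in the chair and gives the 6,7-syn adduct, 7β-isopropyl), and C6 is controlled by C5: with an axial γ-substituent only H5 can point at it without a syn-pentane clash, which places the quaternary C4 anti to the forming bond and gives the anti-Felkin 6α-alkoxide. The step needs carbon attack instead of oxygen attack on the alkyne and 7-exo instead of 8-endo closure: the C4 oxygen is silylated, 5-exo attack by the C6 oxygen would give a strained trans-fused oxabicyclo[3.3.0]octane, and attack of the terminal enol carbon on the internal alkyne carbon is the Markovnikov mode that cationic gold favours.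

Step 12
Reactants: 18 6α-hydroxy-3β,4α-bis(triethylsilyloxy)-1βH,5αH,7αH-guai-10(14)-en-8-one
Product: 20 3β,4α-bis(triethylsilyloxy)-1βH,5αH,7αH-guai-10(14)-ene-6α,8α-diol, via diethylboron chelate 19 (not isolated)
Conditions: Et2BOMe (1.2 equiv), THF/MeOH (4:1), −78 °C; then NaBH4, −78 °C; MeOH co-evaporation
Reagents that add atoms: none
Why: In this Narasaka–Prasad reduction external hydride should attack the boron-chelated β-hydroxy ketone on the face opposite to the α-oriented O–B–O bridge, which gives the 1,3-syn diol (8α-OH).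

Step 13
Reactants: 20 3β,4α-bis(triethylsilyloxy)-1βH,5αH,7αH-guai-10(14)-ene-6α,8α-diol
Product: 21 1βH,5αH,7αH-guai-10(14)-ene-3β,4α,6α,8α-tetraol
Conditions: HF·pyridine, pyridine, THF, 0 °C to 23 °C
Reagents that add atoms: none
Why: Buffered fluoride cleavage should remove both triethylsilyl ethers and leave the exocyclic alkene and the tertiary alcohol intact.

Step 14
Reactants: 21 1βH,5αH,7αH-guai-10(14)-ene-3β,4α,6α,8α-tetraol
Product: 22 3β,6α,8α-triacetoxy-1βH,5αH,7αH-guai-10(14)-en-4α-ol, (1S,3S,4S,5S,6S,7R,8S), the target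
Conditions: Ac2O, pyridine, DMAP (10 mol %), CH2Cl2, 0 °C to 23 °C
Reagents that add atoms: acetic anhydride, CC(=O)OC(C)=O
Why: DMAP-catalysed acetylation should esterify the three secondary hydroxyl groups while the hindered tertiary C4 hydroxyl group stays free.

**Compound list**

1 | (S)-4-(tert-butyldimethylsilyloxy)cyclopent-2-en-1-one | O=C1C=C[C@@H](O[Si](C)(C)C(C)(C)C)C1 | starting material
2 | (S)-4-(tert-butyldimethylsilyloxy)-2-iodocyclopent-2-en-1-one | O=C1C(I)=C[C@@H](O[Si](C)(C)C(C)(C)C)C1 | intermediate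
3 | (S)-4-(tert-butyldimethylsilyloxy)-2-methylcyclopent-2-en-1-one | CC1=C[C@@H](O[Si](C)(C)C(C)(C)C)CC1=O | intermediate
4 | (3S,4S)-4-(tert-butyldimethylsilyloxy)-2-methyl-1-(trimethylsilyloxy)-3-vinylcyclopent-1-ene (vinyl trans to OTBS) | C=C[C@@H]1[C@@H](O[Si](C)(C)C(C)(C)C)CC(O[Si](C)(C)C)=C1C | intermediate
5 | (2S,3R,4S)-4-(tert-butyldimethylsilyloxy)-2-methyl-2-(trimethylsilyloxy)-3-vinylcyclopentan-1-one | C=C[C@@H]1[C@@H](O[Si](C)(C)C(C)(C)C)CC(=O)[C@@]1(C)O[Si](C)(C)C | intermediate
6 | (4R,5S)-5-methyl-5-(trimethylsilyloxy)-4-vinylcyclopent-2-en-1-one | C=C[C@@H]1C=CC(=O)[C@@]1(C)O[Si](C)(C)C | intermediate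
7 | 5-methyl-1,5-bis(trimethylsilyloxy)-3-[(trimethylsilyl)ethynyl]-4-vinylcyclopent-1-ene (alkyne trans to vinyl, vinyl trans to the C5 silyloxy group) | C=C[C@@H]1[C@@H](C#C[Si](C)(C)C)C=C(O[Si](C)(C)C)[C@@]1(C)O[Si](C)(C)C | intermediate
8 | (2S,3R,4S)-4-ethynyl-2-hydroxy-2-methyl-3-vinylcyclopentan-1-one | C=C[C@@H]1[C@@H](C#C)CC(=O)[C@@]1(C)O | intermediate
9 | (1S,2S,4S,5R)-4-ethynyl-1-methyl-5-vinylcyclopentane-1,2-diol | C=C[C@@H]1[C@@H](C#C)C[C@H](O)[C@@]1(C)O | intermediate
10 | bis(triethylsilyl) ether of diol 9 | C=C[C@@H]1[C@@H](C#C)C[C@H](O[Si](CC)(CC)CC)[C@@]1(C)O[Si](CC)(CC)CC | intermediate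
11 | vicinal diol from dihydroxylation of the vinyl group of 10 (mixture at the new carbinol carbon) | OCC(O)[C@@H]1[C@@H](C#C)C[C@H](O[Si](CC)(CC)CC)[C@@]1(C)O[Si](CC)(CC)CC | intermediate
12 | (1R,2S,4S,5S)-2-ethynyl-5-methyl-4,5-bis(triethylsilyloxy)cyclopentane-1-carbaldehyde | O=C[C@@H]1[C@@H](C#C)C[C@H](O[Si](CC)(CC)CC)[C@@]1(C)O[Si](CC)(CC)CC | intermediate
13 | mesityl oxide (4-methylpent-3-en-2-one) | CC(=O)C=C(C)C | starting material
14 | lithium 4-methylpenta-1,3-dien-2-olate | [Li]OC(=C)C=C(C)C | intermediate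
15 | tert-butyldimethyl[(4-methylpenta-1,3-dien-2-yl)oxy]silane | C=C(O[Si](C)(C)C(C)(C)C)C=C(C)C | intermediate
16 | tert-butyldimethyl{[(2E)-4-methyl-1-(4,4,5,5-tetramethyl-1,3,2-dioxaborolan-2-yl)pent-2-en-2-yl]oxy}silane (isopropyl cis to CH2B) | CC(C)/C=C(\CB1OC(C)(C)C(C)(C)O1)O[Si](C)(C)C(C)(C)C | intermediate
17 | pinacol borate of the 6,7-syn allylboration adduct (6α-OBpin, 7β-isopropyl, C8(OTBS)=C9H2 enol silane, C10≡C14 alkyne) | C=C(O[Si](C)(C)C(C)(C)C)[C@@H](C(C)C)[C@H](OB1OC(C)(C)C(C)(C)O1)[C@@H]1[C@@H](C#C)C[C@H](O[Si](CC)(CC)CC)[C@@]1(C)O[Si](CC)(CC)CC | intermediate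
18 | 6α-hydroxy-3β,4α-bis(triethylsilyloxy)-1βH,5αH,7αH-guai-10(14)-en-8-one | C=C1CC(=O)[C@@H](C(C)C)[C@H](O)[C@@H]2[C@@H]1C[C@H](O[Si](CC)(CC)CC)[C@@]2(C)O[Si](CC)(CC)CC | intermediate
19 | 6-O-diethylboryl derivative (boron chelate) of 18 | C=C1CC(=O)[C@@H](C(C)C)[C@H](OB(CC)CC)[C@@H]2[C@@H]1C[C@H](O[Si](CC)(CC)CC)[C@@]2(C)O[Si](CC)(CC)CC | intermediate
20 | 3β,4α-bis(triethylsilyloxy)-1βH,5αH,7αH-guai-10(14)-ene-6α,8α-diol | C=C1C[C@H](O)[C@@H](C(C)C)[C@H](O)[C@@H]2[C@@H]1C[C@H](O[Si](CC)(CC)CC)[C@@]2(C)O[Si](CC)(CC)CC | intermediate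
21 | 1βH,5αH,7αH-guai-10(14)-ene-3β,4α,6α,8α-tetraol | C=C1C[C@H](O)[C@@H](C(C)C)[C@H](O)[C@@H]2[C@@H]1C[C@H](O)[C@@]2(C)O | intermediate
22 | 3β,6α,8α-triacetoxy-1βH,5αH,7αH-guai-10(14)-en-4α-ol, (1S,3S,4S,5S,6S,7R,8S) | C=C1C[C@H](OC(C)=O)[C@@H](C(C)C)[C@H](OC(C)=O)[C@@H]2[C@@H]1C[C@H](OC(C)=O)[C@@]2(C)O | target

**Step count and risks**

Total step count: 14. Longest linear sequence: 12 steps (steps 1–8 and 11–14; steps 9 and 10 make the boron reagent).

Steps most likely to fail:

Step 11 (key step). The allylboration of the hindered, neopentyl-like aldehyde may be slow or poorly face-selective. In the gold stage, oxygen attack on the activated alkyne or protodesilylation of the enol silane may outrun the 7-exo-dig carbocyclisation. The fallback makes the two bonds in separate, known operations, with the C6 oxygen capped before ring closure. It sets out from 12 and comes back at 21.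
- An Evans syn-aldol reaction of 12 with the dibutylboron enolate of (S)-4-benzyl-3-(3-methylbutanoyl)oxazolidin-2-one (Bu2BOTf, i-Pr2NEt, CH2Cl2, −78 °C) would give the aldol imide F1, with C6 and C7 set by the auxiliary.
- Transamidation (MeNHOMe·HCl, AlMe3) would give the Weinreb amide F2, and TESOTf/2,6-lutidine its C6 triethylsilyl ether F3.
- MeMgBr would give the methyl ketone F4, and TESOTf/Et3N the terminal triethylsilyl enol ether F5.
- The same cationic gold catalyst with MeOH would close the ring to the tris(triethylsilyl) ketone F6.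
- HF·pyridine would give the trihydroxy ketone F7, and Et2BOMe/NaBH4 would reduce it to tetraol 21.

Step 10. Hydride and boron may be delivered with the wrong regiochemistry or double-bond geometry, or the boryl enol ether may be lost by hydrolysis or a borotropic shift. The fallback replaces the boron reagent by a reductive aldol reaction and then builds the enol silane in a separate operation. It sets out from 13 (with 12) and comes back at 18.
- Conjugate reduction of 13 with catecholborane (RhCl(PPh3)3 cat., THF, −20 °C) would give the (Z)-boron enolate F8.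
- Addition of 12 at −78 °C would give the syn β-hydroxy methyl ketone F9 through the same closed transition state.
- TMSOTf/Et3N would give the bis(trimethylsilyl) derivative F10 (C6 silyl ether and terminal enol silane).
- The gold/MeOH cyclisation, followed by a citric acid work-up, would give 18.

Step 12. Hydride delivery to the chelated C8 carbonyl from the β-face, syn to the C7 isopropyl group, may be slow, so that α-face attack erodes the C8 selectivity. The fallback sets C8 by internal delivery and then inverts it. It sets out from 18 and comes back at 22.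
- Evans–Saksena reduction (Me4NBH(OAc)3, AcOH/MeCN) would deliver hydride from the C6 hydroxyl group and give the 6α,8β-diol F11.
- Mitsunobu inversion at the less hindered C8 hydroxyl group with acetic acid (PPh3, DIAD) would give the 8α-acetate F12.
- HF·pyridine would give the desilylated 8α-acetate F13, and Ac2O/pyridine/DMAP would complete 22.

Further compounds
F1 | step 11 | Evans syn-aldol imide (6α-OH, 7β-isopropyl, (S)-4-benzyloxazolidinone on C8) | O=C1OC[C@H](Cc2ccccc2)N1C(=O)[C@@H](C(C)C)[C@H](O)[C@@H]1[C@@H](C#C)C[C@H](O[Si](CC)(CC)CC)[C@@]1(C)O[Si](CC)(CC)CC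
F2 | step 11 | Weinreb amide of the aldol adduct | CON(C)C(=O)[C@@H](C(C)C)[C@H](O)[C@@H]1[C@@H](C#C)C[C@H](O[Si](CC)(CC)CC)[C@@]1(C)O[Si](CC)(CC)CC
F3 | step 11 | C6 triethylsilyl ether of the Weinreb amide | CON(C)C(=O)[C@@H](C(C)C)[C@H](O[Si](CC)(CC)CC)[C@@H]1[C@@H](C#C)C[C@H](O[Si](CC)(CC)CC)[C@@]1(C)O[Si](CC)(CC)CC
F4 | step 11 | tris(triethylsilyl) methyl ketone | CC(=O)[C@@H](C(C)C)[C@H](O[Si](CC)(CC)CC)[C@@H]1[C@@H](C#C)C[C@H](O[Si](CC)(CC)CC)[C@@]1(C)O[Si](CC)(CC)CC
F5 | step 11 | terminal triethylsilyl enol ether of F4 | C=C(O[Si](CC)(CC)CC)[C@@H](C(C)C)[C@H](O[Si](CC)(CC)CC)[C@@H]1[C@@H](C#C)C[C@H](O[Si](CC)(CC)CC)[C@@]1(C)O[Si](CC)(CC)CC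
F6 | step 11 | 3β,4α,6α-tris(triethylsilyloxy)-1βH,5αH,7αH-guai-10(14)-en-8-one | C=C1CC(=O)[C@@H](C(C)C)[C@H](O[Si](CC)(CC)CC)[C@@H]2[C@@H]1C[C@H](O[Si](CC)(CC)CC)[C@@]2(C)O[Si](CC)(CC)CC
F7 | step 11 | 3β,4α,6α-trihydroxy-1βH,5αH,7αH-guai-10(14)-en-8-one | C=C1CC(=O)[C@@H](C(C)C)[C@H](O)[C@@H]2[C@@H]1C[C@H](O)[C@@]2(C)O
F8 | step 10 | (Z)-catecholboron enolate of 4-methylpentan-2-one | CC(C)/C=C(/C)OB1Oc2ccccc2O1
F9 | step 10 | syn β-hydroxy methyl ketone (6α-OH, 7β-isopropyl, C8 ketone, C9 methyl) | CC(=O)[C@@H](C(C)C)[C@H](O)[C@@H]1[C@@H](C#C)C[C@H](O[Si](CC)(CC)CC)[C@@]1(C)O[Si](CC)(CC)CC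
F10 | step 10 | bis(trimethylsilyl) derivative of F9 (C6 silyl ether, terminal enol silane) | C=C(O[Si](C)(C)C)[C@@H](C(C)C)[C@H](O[Si](C)(C)C)[C@@H]1[C@@H](C#C)C[C@H](O[Si](CC)(CC)CC)[C@@]1(C)O[Si](CC)(CC)CC
F11 | step 12 | 3β,4α-bis(triethylsilyloxy)-1βH,5αH,7αH-guai-10(14)-ene-6α,8β-diol | C=C1C[C@@H](O)[C@@H](C(C)C)[C@H](O)[C@@H]2[C@@H]1C[C@H](O[Si](CC)(CC)CC)[C@@]2(C)O[Si](CC)(CC)CC
F12 | step 12 | 8α-acetoxy-3β,4α-bis(triethylsilyloxy)-1βH,5αH,7αH-guai-10(14)-en-6α-ol | C=C1C[C@H](OC(C)=O)[C@@H](C(C)C)[C@H](O)[C@@H]2[C@@H]1C[C@H](O[Si](CC)(CC)CC)[C@@]2(C)O[Si](CC)(CC)CC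
F13 | step 12 | 8α-acetoxy-1βH,5αH,7αH-guai-10(14)-ene-3β,4α,6α-triol | C=C1C[C@H](OC(C)=O)[C@@H](C(C)C)[C@H](O)[C@@H]2[C@@H]1C[C@H](O)[C@@]2(C)O
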